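## Analysis of the target

The target is a flavone: benzo ring A (C4a, C5–C8, C8a) is fused to the pyranone ring C (O1, C2, C3, C4), with the phenyl ring B on C2, a methoxy group on C5, a free hydroxyl on C7 and, on C8, a piperidine attached through its C2' (piperidine atoms N1', C2'–C6'). C2' is the only stereocenter; it is (R), benzylic and bonded to nitrogen, so there is no relative configuration to control, but the absolute one must be set and then kept. C2' is wedged between two ortho oxygens, the C7 hydroxyl and O1 on C8a, which shield it and also make the C2'–N1' bond labile: next to a free phenol it can ionise to an ortho-quinone methide under acid or heat, which would racemise the centre or open the ring. The other sensitive groups are the secondary amine (it binds late transition metals and would be acylated under carbonylation), the acidic C7 phenol, and the pyranone enone, which would not survive hydrogenation or strong nucleophiles, so ring C is best built after all reductions. The oxygen pattern of ring A (OMe at C5, OH at C7, carbon at C8) stops being a regiochemical problem when ring C is closed last, because a 2,6-dioxygenated 4-methoxyphenyl group on C2' is locally symmetric and annulation through either oxygen gives the same flavone. The difficulty therefore lies in making the crowded, configurationally fragile aryl–C2'–N unit as one enantiomer and closing a piperidine around it. The plan rests on the C4'–C5' bond, which lies across the piperidine from C2', out of reach of the C7 and C8a oxygens: it can be made last in the nitrogen ring, as a C4'=C5' double bond by olefin metathesis, after C2' has been set in an open-chain compound.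

## Retrosynthetic reasoning

**27 to 26.** The last disconnection is the bond between N1' and its tert-butoxycarbonyl group. The amine stays masked as carbamate 26 until the end because a free secondary amine would interfere with every metal-catalysed step. In 26 ring A is deactivated by the C4 carbonyl, so a short acid treatment should not ionise C2'–N1'.

**26 to 22, 23 and 24.** Ring C is cut at C4a–C4, C4–C3 and O1–C2, which removes 23 and 24 and leaves the iodophenol 22. Cutting here keeps the reducible, nucleophile-sensitive pyranone out of all earlier steps. The forward reaction has to insert 24 into the aryl–iodine bond, couple the acyl group with 23 and close the pyranone through the phenol ortho to the new ketone; the second phenol is para to it and cannot compete.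

**22 to 20.** The C–I bond is cut to give the resorcinol 20. Its two free ring positions are interchanged by rotation about the aryl–C2' bond, so mono-iodination can give only one constitution. The forward step only has to stop after one iodine.

**20 to 19.** Compound 20 is traced to the tetrahydropyridine 19 by restoring the two benzyl ethers and the C4'=C5' double bond. Benzyl ethers are chosen because one neutral hydrogenation then saturates the alkene and frees both phenols, and because, as ethers, they block quinone-methide formation at C2' during the earlier acidic and basic steps.

**19 to 18 (key disconnection).** The piperidine is opened at C4'=C5' to the diene 18. N1'–C2' and C2'–C3' both end at the crowded stereocenter, and closing the ring there would merge ring formation with stereocontrol. N1'–C6' would require a ring-closing substitution at a nitrogen shielded by the aryl group. C4'–C5' is the ring bond farthest from C2'; in 18 both its carbons are unhindered terminal alkene carbons, and its closure does not depend on the configuration already present. The gain is that the ring is made by a reaction of very wide scope at a site the ortho oxygens cannot influence. The forward step only has to favour cyclisation over chain growth.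

**18 to 16 and 17.** The N1'–C6' bond is cut to give carbamate 16 and the allyl halide 17. The single acidic N–H of the carbamate allows clean mono-alkylation in a separate step.

**16 to 13.** The nitrogen substituent is exchanged: the sulfinyl group of 13 is removed to the amine 15, which is capped as the carbamate. The sulfur auxiliary has done its work after the addition and would interfere with the palladium steps, while the carbamate is needed through metathesis, hydrogenation and carbonylation.

**13 to 11 and 12, and 11 to 9 and 10.** The C2'–C3' bond is cut to give the sulfinyl aldimine 11 and the allyl nucleophile 12. This is where C2' is set, in an open-chain compound whose diastereomers can still be purified. An allyl group is chosen because it is reactive enough for a di-ortho-substituted aldimine and carries the alkene later needed for metathesis. Imine 11 comes from aldehyde 9 and the auxiliary 10 by condensation.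

**9 to 7 and 8, 7 to 6, 6 to 3 and 4, 3 to 1 and 2.** The formyl carbon, which becomes C2', is attached to the ring by directed ortho-lithiation of 3 and trapping with 4. Benzyl ethers are not used at this stage: a benzyloxy group directs no better than a methoxy group, so three ring positions would compete, and its benzylic hydrogens are themselves removed by alkyllithiums. The acetal ethers of 3 out-direct the methoxy group and place the metal between them. The price is an exchange of protecting groups (6 to 7 to 9), two simple steps that secure the regiochemistry. Compound 3 comes from 1 and 2.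

## Alternatives that were turned down

**Alternative 1:** three-component carbonylative annulation as the carrier of the plan.
- Disconnection: ring C at C4a–C4, C4–C3 and O1–C2, back to the ortho-iodophenol tert-butyl (2R)-2-(2,6-dihydroxy-3-iodo-4-methoxyphenyl)piperidine-1-carboxylate A2, the alkyne 23 and 24.
- Forward key step: PdCl2(PPh3)2 under CO in an amine would carbonylate the aryl iodide, couple the acyl group with the alkyne and close the pyranone, giving tert-butyl (2R)-2-(7-hydroxy-5-methoxy-4-oxo-2-phenyl-4H-chromen-8-yl)piperidine-1-carboxylate A1.
- For it: three bonds and a ring in one operation from simple partners; it uses the local symmetry of the ring A precursor; ring B enters late.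
- Against it: it leaves the real problem, the crowded stereocenter C2', unaddressed. The iodide is flanked by OH and OMe on a very electron-rich ring, so CO insertion must compete with direct alkynylation (leading to a benzofuran) and with amine capture of the acylpalladium. Hot amine next to a benzylic C–N bond ortho to a phenol also puts the configuration at risk.
- Comparison: on ring C this alternative is exactly as strong as the chosen plan, which adopts the same annulation as step 12 (A2 and A1 are compounds 22 and 26). The difference is where the plan's weight sits: the chosen strategy puts its defining step on the piperidine, in a reaction of high reliability, and treats the annulation as an endgame step with a classical fallback.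

**Alternative 2:** Grignard addition to a sulfinyl imine with ring closure in the same flask.
- Disconnection: C2'–C3' and N1'–C6' together, back to (S)-N-[(E)-[4-methoxy-2,6-bis(methoxymethoxy)phenyl]methylidene]-2-methylpropane-2-sulfinamide A4 and 4-chlorobutylmagnesium bromide A5.
- Forward key step: the Grignard reagent adds to the imine carbon and the nitrogen anion then displaces chloride, giving (2R)-1-[(S)-tert-butylsulfinyl]-2-[4-methoxy-2,6-bis(methoxymethoxy)phenyl]piperidine A3.
- For it: stereocenter and ring are made in one flask; the acetal ethers used for the lithiation are carried on without exchange; no metathesis catalyst and no alkene to reduce. It is about four steps shorter than the chosen route, and this is conceded.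
- Against it: both new bonds are made at or next to the most hindered atom. A primary alkyl Grignard reagent is far less reactive toward a di-ortho-substituted aldimine than an allyl reagent, which adds through a cyclic six-centre path. The magnesium sulfinamide is a weak nucleophile for a primary chloride, and its nitrogen is shielded by the aryl group, so the closure would probably need a separate, stronger base. The ortho acetal oxygens can chelate magnesium in competition with the sulfinyl oxygen, which makes the facial selectivity uncertain. The acid that later removes the sulfinyl group also removes the acetals, exposing a free benzylic amine between two phenols before nitrogen can be re-protected.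
- Comparison: the chosen strategy pays in steps but separates the tasks. The stereocenter comes from a fast allyl addition and is checked on the open-chain compound 13; nitrogen is alkylated with a reactive allylic bromide in its own step; the ring bond is made far from the crowding; the phenols stay benzylated until nitrogen is a carbamate.

**Alternative 3:** chiral phosphoric acid closure onto an ortho-quinone methide.
- Disconnection: N1'–C2', back to tert-butyl N-[(E)-5-(2,6-dihydroxy-4-methoxyphenyl)pent-4-en-1-yl]carbamate A7.
- Forward key step: a BINOL-derived chiral phosphoric acid protonates the styrene to the quinone methide tert-butyl N-[5-(2-hydroxy-4-methoxy-6-oxocyclohexa-2,4-dien-1-ylidene)pentyl]carbamate A8, and the carbamate nitrogen adds to C2' within the chiral ion pair, giving tert-butyl (2R)-2-(2,6-dihydroxy-4-methoxyphenyl)piperidine-1-carboxylate A6.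
- For it: catalytic asymmetric induction, no auxiliary, no phenol protection, and direct access to A6, which is compound 20 of the chosen route, in roughly half the steps. On step economy and atom economy it is clearly stronger.
- Against it: the enantioselectivity depends on an ion pair whose substrate has a second free hydroxyl that can bind the catalyst in a competing way. The nucleophile is a weakly nucleophilic carbamate at the end of a flexible chain. The very electron-rich quinone methide can alkylate another resorcinol ring instead. Most seriously, the product's C2'–N1' bond is the bond the same acid can re-ionise, so the addition is reversible and the enantiomeric purity can erode under the reaction conditions.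
- Comparison: the chosen strategy uses a stoichiometric auxiliary and more steps, but its stereochemical outcome follows a well-understood cyclic model, its diastereomers are separable, and the benzyl ethers make quinone-methide formation impossible until the stereocenter is locked in the ring as a carbamate.

Key step: step 9

Assumption: the ring position of 3 between the two methoxymethoxy groups is taken to be lithiated in preference to the two positions next to the methoxy group, as the stronger directing power of the acetal ethers predicts.

## Route

Step 1
Reactants: 1 5-methoxyresorcinol (5-methoxybenzene-1,3-diol); 2 chloromethyl methyl ether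
Product: 3 1-methoxy-3,5-bis(methoxymethoxy)benzene
Conditions: NaH, MOMCl, DMF, 0 °C → rt
Reagents that add atoms: chloromethyl methyl ether, COCCl
Why: Williamson etherification of both sodium phenoxides; the hard chloromethyl ether reacts at oxygen, not at ring carbon.

Step 2
Reactants: 3 1-methoxy-3,5-bis(methoxymethoxy)benzene; 4 N,N-dimethylformamide
Product: 6 4-methoxy-2,6-bis(methoxymethoxy)benzaldehyde, via aryllithium 5 (not isolated)
Conditions: n-BuLi, THF, 0 °C; DMF, 0 °C → rt; H2O
Reagents that add atoms: N,N-dimethylformamide, CN(C)C=O
Why: Directed ortho-metalation: the two acetal ethers chelate lithium and acidify the hydrogen between them more than one acetal and one methoxy group do, so deprotonation should occur there. Aryllithium 5 is formylated by DMF, and the adduct collapses to the aldehyde on hydrolysis.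

Step 3
Reactants: 6 4-methoxy-2,6-bis(methoxymethoxy)benzaldehyde
Product: 7 2,6-dihydroxy-4-methoxybenzaldehyde
Conditions: HCl (cat.), MeOH, 50 °C
Reagents that add atoms: none
Why: Acid-catalysed methanolysis of the two aryl acetal ethers; the formyl group deactivates the ring toward the formaldehyde equivalent that is released.

Step 4
Reactants: 7 2,6-dihydroxy-4-methoxybenzaldehyde; 8 benzyl bromide
Product: 9 2,6-bis(benzyloxy)-4-methoxybenzaldehyde
Conditions: BnBr, K2CO3, DMF, 60 °C
Reagents that add atoms: benzyl bromide, BrCc1ccccc1
Why: Williamson etherification; the phenols are hydrogen-bonded to the carbonyl and need warm DMF, and the carbonyl-deactivated ring should not undergo C-benzylation.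

Step 5
Reactants: 9 2,6-bis(benzyloxy)-4-methoxybenzaldehyde; 10 (S)-tert-butanesulfinamide
Product: 11 (S)-N-[(E)-[2,6-bis(benzyloxy)-4-methoxyphenyl]methylidene]-2-methylpropane-2-sulfinamide
Conditions: Ti(OEt)4, THF, 65 °C
Reagents that add atoms: (S)-tert-butanesulfinamide, CC(C)(C)[S@](=O)N
Why: Lewis-acid-mediated condensation of the aldehyde with the sulfinamide; Ti(OEt)4 activates the hindered, electron-rich carbonyl and consumes the water, and the E imine is the only stable geometry.

Step 6
Reactants: 11 (S)-N-[(E)-[2,6-bis(benzyloxy)-4-methoxyphenyl]methylidene]-2-methylpropane-2-sulfinamide; 12 allylmagnesium bromide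
Product: 13 (S)-N-[(1R)-1-[2,6-bis(benzyloxy)-4-methoxyphenyl]but-3-en-1-yl]-2-methylpropane-2-sulfinamide
Conditions: allylmagnesium bromide (Et2O), CH2Cl2, −78 °C; H2O
Reagents that add atoms: allylmagnesium bromide, C=CC[Mg]Br
Why: 1,2-Addition of a Grignard reagent to an N-tert-butanesulfinyl aldimine in a non-coordinating solvent. Magnesium binds the sulfinyl oxygen in a chair-like six-membered transition state with the tert-butyl and aryl groups equatorial, which delivers the allyl group to the Re face of the imine carbon of the (S)-sulfinyl imine and should set C2' as (R). Any minor diastereomer can be removed from 13 by chromatography or crystallisation.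

Step 7
Reactants: 13 (S)-N-[(1R)-1-[2,6-bis(benzyloxy)-4-methoxyphenyl]but-3-en-1-yl]-2-methylpropane-2-sulfinamide; 14 di-tert-butyl dicarbonate
Product: 16 tert-butyl N-[(1R)-1-[2,6-bis(benzyloxy)-4-methoxyphenyl]but-3-en-1-yl]carbamate, via primary amine 15 (not isolated)
Conditions: HCl (4 M in dioxane), MeOH, 0 °C; evaporate; Boc2O, NaHCO3, THF–H2O, rt
Reagents that add atoms: di-tert-butyl dicarbonate, CC(C)(C)OC(=O)OC(=O)OC(C)(C)C
Why: Acidic methanolysis of the N–S bond gives amine 15 as its hydrochloride, which is acylated by Boc2O after neutralisation. The acid treatment is kept short and cold so that the protonated benzylic C–N bond on the trialkoxy ring does not ionise; benzyl ethers and alkene are inert.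

Step 8
Reactants: 16 tert-butyl N-[(1R)-1-[2,6-bis(benzyloxy)-4-methoxyphenyl]but-3-en-1-yl]carbamate; 17 allyl bromide
Product: 18 tert-butyl N-allyl-N-[(1R)-1-[2,6-bis(benzyloxy)-4-methoxyphenyl]but-3-en-1-yl]carbamate
Conditions: NaH, allyl bromide, DMF, 0 °C → rt
Reagents that add atoms: allyl bromide, C=CCBr
Why: N-Alkylation of a sodium carbamate by SN2 displacement on a reactive allylic bromide; the single N–H guarantees mono-alkylation and C2' has no acidic hydrogen that could epimerise.

Step 9
Reactants: 18 tert-butyl N-allyl-N-[(1R)-1-[2,6-bis(benzyloxy)-4-methoxyphenyl]but-3-en-1-yl]carbamate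
Product: 19 tert-butyl (2R)-2-[2,6-bis(benzyloxy)-4-methoxyphenyl]-3,6-dihydro-2H-pyridine-1-carboxylate
Conditions: second-generation Grubbs catalyst RuCl2(H2IMes)(PCy3)(=CHPh) (5 mol %), CH2Cl2 (0.01 M), 40 °C
Reagents that add atoms: none
Why: Olefin ring-closing metathesis: after loss of PCy3 the 14-electron ruthenium benzylidene exchanges with the more exposed N-allyl terminus of 18 by [2+2] cycloaddition and cycloreversion. The new ruthenium alkylidene adds across the homoallyl alkene to a ruthenacyclobutane, and its cycloreversion releases 19 and a ruthenium methylidene, which re-enters the cycle with loss of ethylene. The closest known reaction type is the ring-closing metathesis of N-alkoxycarbonyl N-allyl homoallylamines to 1,2,3,6-tetrahydropyridines, widely used for 2-substituted piperidines. The one ring formed is the six-membered nitrogen ring, closed at C4'=C5' from an aza-1,7-diene, and the ring size fixes the cis geometry of the new alkene. No stereocenter is created, and C2' keeps its configuration because none of its bonds takes part and no acid or base is present. The selectivity needed is ring closure over intermolecular metathesis; a strain-free six-membered ring, high dilution, the escape of ethylene and the origin of the two alkenyl arms on the adjacent atoms N1' and C2' should secure it. The carbamate removes the basicity of nitrogen so that it cannot bind ruthenium, and both reacting alkenes are monosubstituted, the nearer one separated from the crowded C2' by the C3' methylene.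

Step 10
Reactants: 19 tert-butyl (2R)-2-[2,6-bis(benzyloxy)-4-methoxyphenyl]-3,6-dihydro-2H-pyridine-1-carboxylate
Product: 20 tert-butyl (2R)-2-(2,6-dihydroxy-4-methoxyphenyl)piperidine-1-carboxylate
Conditions: H2 (1 atm), Pd/C, EtOAc–MeOH, rt
Reagents that add atoms: none
Why: Heterogeneous hydrogenation saturates the C4'=C5' alkene and hydrogenolyses both benzyl ethers in one operation. The benzylic C2'–N bond of a carbamate should resist hydrogenolysis under neutral conditions, and no stereocenter is formed or touched.

Step 11
Reactants: 20 tert-butyl (2R)-2-(2,6-dihydroxy-4-methoxyphenyl)piperidine-1-carboxylate; 21 N-iodosuccinimide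
Product: 22 tert-butyl (2R)-2-(2,6-dihydroxy-3-iodo-4-methoxyphenyl)piperidine-1-carboxylate
Conditions: NIS (1.0 equiv), MeCN, −20 °C, dark
Reagents that add atoms: N-iodosuccinimide, O=C1CCC(=O)N1I
Why: Electrophilic aromatic iodination of a highly activated ring. The two free positions are equivalent by rotation about the aryl–C2' bond, so one mono-iodide results; one equivalent at low temperature limits a second iodination.

Step 12
Reactants: 22 tert-butyl (2R)-2-(2,6-dihydroxy-3-iodo-4-methoxyphenyl)piperidine-1-carboxylate; 23 phenylacetylene; 24 carbon monoxide
Product: 26 tert-butyl (2R)-2-(7-hydroxy-5-methoxy-4-oxo-2-phenyl-4H-chromen-8-yl)piperidine-1-carboxylate, via alkynone 25 (not isolated)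
Conditions: PdCl2(PPh3)2 (5 mol %), CO (10 atm), Et2NH, 90 °C
Reagents that add atoms: phenylacetylene, C#Cc1ccccc1; carbon monoxide, [C-]#[O+]
Why: Palladium-catalysed carbonylative Sonogashira coupling followed by annulation: oxidative addition of the C–I bond to zerovalent palladium, CO insertion and coupling with the acetylide give alkynone 25. The phenol ortho to the ketone then closes the pyranone by amine-assisted 6-endo conjugate addition; the other phenol is para to the ketone and becomes the C7 hydroxyl.

Step 13
Reactants: 26 tert-butyl (2R)-2-(7-hydroxy-5-methoxy-4-oxo-2-phenyl-4H-chromen-8-yl)piperidine-1-carboxylate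
Product: 27 7-hydroxy-5-methoxy-2-phenyl-8-[(2R)-piperidin-2-yl]-4H-chromen-4-one (CNP0140822.1)
Conditions: HCl (4 M in dioxane), CH2Cl2, 0 °C → rt; aq NaHCO3
Reagents that add atoms: none
Why: Acidolysis of the tert-butyl carbamate (loss of the tert-butyl cation, then decarboxylation). The flavone is acid-stable, and C2' should hold because ring A is now deactivated by the C4 carbonyl and the liberated amine is protonated.

## Compound list

1 | 5-methoxyresorcinol | COc1cc(O)cc(O)c1 | starting material
2 | chloromethyl methyl ether | COCCl | starting material
3 | 1-methoxy-3,5-bis(methoxymethoxy)benzene | COCOc1cc(OC)cc(OCOC)c1 | intermediate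
4 | N,N-dimethylformamide | CN(C)C=O | starting material
5 | [4-methoxy-2,6-bis(methoxymethoxy)phenyl]lithium | [Li]c1c(OCOC)cc(OC)cc1OCOC | intermediate
6 | 4-methoxy-2,6-bis(methoxymethoxy)benzaldehyde | COCOc1cc(OC)cc(OCOC)c1C=O | intermediate
7 | 2,6-dihydroxy-4-methoxybenzaldehyde | COc1cc(O)c(C=O)c(O)c1 | intermediate
8 | benzyl bromide | BrCc1ccccc1 | starting material
9 | 2,6-bis(benzyloxy)-4-methoxybenzaldehyde | COc1cc(OCc2ccccc2)c(C=O)c(OCc2ccccc2)c1 | intermediate
10 | (S)-tert-butanesulfinamide | CC(C)(C)[S@](=O)N | starting material
11 | (S)-N-[(E)-[2,6-bis(benzyloxy)-4-methoxyphenyl]methylidene]-2-methylpropane-2-sulfinamide | COc1cc(OCc2ccccc2)c(/C=N/[S@@](=O)C(C)(C)C)c(OCc2ccccc2)c1 | intermediate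
12 | allylmagnesium bromide | C=CC[Mg]Br | starting material
13 | (S)-N-[(1R)-1-[2,6-bis(benzyloxy)-4-methoxyphenyl]but-3-en-1-yl]-2-methylpropane-2-sulfinamide | COc1cc(OCc2ccccc2)c([C@@H](CC=C)N[S@@](=O)C(C)(C)C)c(OCc2ccccc2)c1 | intermediate
14 | di-tert-butyl dicarbonate | CC(C)(C)OC(=O)OC(=O)OC(C)(C)C | starting material
15 | (1R)-1-[2,6-bis(benzyloxy)-4-methoxyphenyl]but-3-en-1-amine (present in the flask as its hydrochloride) | COc1cc(OCc2ccccc2)c([C@@H](CC=C)N)c(OCc2ccccc2)c1 | intermediate
16 | tert-butyl N-[(1R)-1-[2,6-bis(benzyloxy)-4-methoxyphenyl]but-3-en-1-yl]carbamate | COc1cc(OCc2ccccc2)c([C@@H](CC=C)NC(=O)OC(C)(C)C)c(OCc2ccccc2)c1 | intermediate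
17 | allyl bromide | C=CCBr | starting material
18 | tert-butyl N-allyl-N-[(1R)-1-[2,6-bis(benzyloxy)-4-methoxyphenyl]but-3-en-1-yl]carbamate | COc1cc(OCc2ccccc2)c([C@@H](CC=C)N(CC=C)C(=O)OC(C)(C)C)c(OCc2ccccc2)c1 | intermediate
19 | tert-butyl (2R)-2-[2,6-bis(benzyloxy)-4-methoxyphenyl]-3,6-dihydro-2H-pyridine-1-carboxylate | COc1cc(OCc2ccccc2)c([C@H]2CC=CCN2C(=O)OC(C)(C)C)c(OCc2ccccc2)c1 | intermediate
20 | tert-butyl (2R)-2-(2,6-dihydroxy-4-methoxyphenyl)piperidine-1-carboxylate | COc1cc(O)c([C@H]2CCCCN2C(=O)OC(C)(C)C)c(O)c1 | intermediate
21 | N-iodosuccinimide | O=C1CCC(=O)N1I | starting material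
22 | tert-butyl (2R)-2-(2,6-dihydroxy-3-iodo-4-methoxyphenyl)piperidine-1-carboxylate | COc1cc(O)c([C@H]2CCCCN2C(=O)OC(C)(C)C)c(O)c1I | intermediate
23 | phenylacetylene | C#Cc1ccccc1 | starting material
24 | carbon monoxide | [C-]#[O+] | starting material
25 | tert-butyl (2R)-2-[2,6-dihydroxy-4-methoxy-3-(3-phenylprop-2-ynoyl)phenyl]piperidine-1-carboxylate | COc1cc(O)c([C@H]2CCCCN2C(=O)OC(C)(C)C)c(O)c1C(=O)C#Cc1ccccc1 | intermediate
26 | tert-butyl (2R)-2-(7-hydroxy-5-methoxy-4-oxo-2-phenyl-4H-chromen-8-yl)piperidine-1-carboxylate | COc1cc(O)c([C@H]2CCCCN2C(=O)OC(C)(C)C)c2oc(-c3ccccc3)cc(=O)c12 | intermediate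
27 | 7-hydroxy-5-methoxy-2-phenyl-8-[(2R)-piperidin-2-yl]-4H-chromen-4-one (CNP0140822.1) | COc1cc(O)c([C@H]2CCCCN2)c2oc(-c3ccccc3)cc(=O)c12 | target

## Step count and least certain steps

Total: 13 steps. Longest linear sequence: 13 steps (1 to 27); the route is fully linear.

**Step 9 (key step).**
- What may go wrong: migration of the N-allyl double bond toward nitrogen, caused by ruthenium hydride species from catalyst decay, after which metathesis closes a smaller ring or strips the propenyl group. Intermolecular metathesis at the exposed N-allyl terminus is also possible if the homoallyl alkene, which lies near the two benzyloxy groups, engages slowly.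
- Fallback: a ring closure that needs no second alkene. It sets out from 16. Rhodium-catalysed linear hydroformylation (Rh(acac)(CO)2, BIPHEPHOS, CO/H2, THF, 60 °C) of the terminal alkene should give the aldehyde tert-butyl N-[(1R)-1-[2,6-bis(benzyloxy)-4-methoxyphenyl]-5-oxopentyl]carbamate F1. F1 closes onto the carbamate nitrogen and, with a trace of pyridinium p-toluenesulfonate, dehydrates to the cyclic enecarbamate tert-butyl (2R)-2-[2,6-bis(benzyloxy)-4-methoxyphenyl]-3,4-dihydro-2H-pyridine-1-carboxylate F2. Hydrogenation over Pd/C then saturates F2 and removes the benzyl ethers, and the route is rejoined at 20.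

**Step 12.**
- What may go wrong: slow CO insertion at an aryl–palladium centre flanked by OH and OMe on an electron-rich ring, so that direct alkynylation followed by furan closure, or capture of the acylpalladium by the amine, overtakes the annulation. Heating in amine may also erode the configuration at C2' through reversible opening of the benzylic C–N bond next to the phenol.
- Fallback: stepwise construction of ring C without carbon monoxide. It sets out from 22. Stille coupling with tributyl(1-ethoxyvinyl)stannane (PdCl2(PPh3)2, toluene, 90 °C) gives the enol ether tert-butyl (2R)-2-[3-(1-ethoxyethenyl)-2,6-dihydroxy-4-methoxyphenyl]piperidine-1-carboxylate F3. Brief treatment with dilute aqueous acid hydrolyses F3 to the methyl ketone tert-butyl (2R)-2-(3-acetyl-2,6-dihydroxy-4-methoxyphenyl)piperidine-1-carboxylate F4. Claisen–Schmidt condensation with benzaldehyde (KOH, EtOH) gives the chalcone tert-butyl (2R)-2-[2,6-dihydroxy-4-methoxy-3-[(E)-3-phenylprop-2-enoyl]phenyl]piperidine-1-carboxylate F5. Oxidative cyclisation with catalytic I2 in DMSO at 110 °C closes the pyranone, and the route is rejoined at 26.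

**Step 11.**
- What may go wrong: a second iodination, because the first iodine hardly deactivates a free resorcinol ring, and oxidation of the electron-rich diphenol by the iodinating agent.
- Fallback: iodination at the less activated ether stage. It sets out from 19. Hydrogenation of the ring alkene alone with H2 over RhCl(PPh3)3 leaves the benzyl ethers and gives tert-butyl (2R)-2-[2,6-bis(benzyloxy)-4-methoxyphenyl]piperidine-1-carboxylate F6. NIS in MeCN then gives the mono-iodide tert-butyl (2R)-2-[2,6-bis(benzyloxy)-3-iodo-4-methoxyphenyl]piperidine-1-carboxylate F7. BCl3 with pentamethylbenzene as cation trap (CH2Cl2, −78 °C) cleaves both benzyl ethers without touching the aryl iodide, and the route is rejoined at 22.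

**Step 6.**
- What may go wrong: poor or reversed facial selectivity, because magnesium can be chelated by an ortho benzyloxy oxygen instead of the sulfinyl oxygen and the di-ortho-substituted aryl group is twisted out of the imine plane, which disturbs the chair model. A modest ratio is first met by separating the diastereomers of 13.
- Fallback: stereocontrol by resolution instead of an auxiliary. It sets out from 9. Aminoallylation with ammonia and allylboronic acid pinacol ester in ethanol gives racemic 1-[2,6-bis(benzyloxy)-4-methoxyphenyl]but-3-en-1-amine F8. F8 is resolved by fractional crystallisation with an enantiopure carboxylic acid chosen by screening, or by chromatography on a chiral stationary phase, and the (R)-amine rejoins the route at 15.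

**Step 8.**
- What may go wrong: incomplete N-alkylation, because the carbamate nitrogen is shielded by the two ortho benzyloxy groups and the tert-butyl group.
- Fallback: alkylation before acylation. It sets out from 15, isolated as the free base. Mono-allylation with allyl bromide and K2CO3 in MeCN gives (1R)-N-allyl-1-[2,6-bis(benzyloxy)-4-methoxyphenyl]but-3-en-1-amine F9; the crowding that hampers step 8 here disfavours a second allylation. Acylation of F9 with Boc2O (THF, 50 °C) rejoins the route at 18.

## Further compounds

F1 | step 9 | tert-butyl N-[(1R)-1-[2,6-bis(benzyloxy)-4-methoxyphenyl]-5-oxopentyl]carbamate | COc1cc(OCc2ccccc2)c([C@@H](CCCC=O)NC(=O)OC(C)(C)C)c(OCc2ccccc2)c1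
F2 | step 9 | tert-butyl (2R)-2-[2,6-bis(benzyloxy)-4-methoxyphenyl]-3,4-dihydro-2H-pyridine-1-carboxylate | COc1cc(OCc2ccccc2)c([C@H]2CCC=CN2C(=O)OC(C)(C)C)c(OCc2ccccc2)c1
F3 | step 12 | tert-butyl (2R)-2-[3-(1-ethoxyethenyl)-2,6-dihydroxy-4-methoxyphenyl]piperidine-1-carboxylate | CCOC(=C)c1c(OC)cc(O)c([C@H]2CCCCN2C(=O)OC(C)(C)C)c1O
F4 | step 12 | tert-butyl (2R)-2-(3-acetyl-2,6-dihydroxy-4-methoxyphenyl)piperidine-1-carboxylate | CC(=O)c1c(OC)cc(O)c([C@H]2CCCCN2C(=O)OC(C)(C)C)c1O
F5 | step 12 | tert-butyl (2R)-2-[2,6-dihydroxy-4-methoxy-3-[(E)-3-phenylprop-2-enoyl]phenyl]piperidine-1-carboxylate | O=C(/C=C/c1ccccc1)c1c(OC)cc(O)c([C@H]2CCCCN2C(=O)OC(C)(C)C)c1O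
F6 | step 11 | tert-butyl (2R)-2-[2,6-bis(benzyloxy)-4-methoxyphenyl]piperidine-1-carboxylate | COc1cc(OCc2ccccc2)c([C@H]2CCCCN2C(=O)OC(C)(C)C)c(OCc2ccccc2)c1
F7 | step 11 | tert-butyl (2R)-2-[2,6-bis(benzyloxy)-3-iodo-4-methoxyphenyl]piperidine-1-carboxylate | COc1cc(OCc2ccccc2)c([C@H]2CCCCN2C(=O)OC(C)(C)C)c(OCc2ccccc2)c1I
F8 | step 6 | racemic 1-[2,6-bis(benzyloxy)-4-methoxyphenyl]but-3-en-1-amine | COc1cc(OCc2ccccc2)c(C(CC=C)N)c(OCc2ccccc2)c1
F9 | step 8 | (1R)-N-allyl-1-[2,6-bis(benzyloxy)-4-methoxyphenyl]but-3-en-1-amine | COc1cc(OCc2ccccc2)c([C@@H](CC=C)NCC=C)c(OCc2ccccc2)c1
A1 | alternative 1 | tert-butyl (2R)-2-(7-hydroxy-5-methoxy-4-oxo-2-phenyl-4H-chromen-8-yl)piperidine-1-carboxylate | COc1cc(O)c([C@H]2CCCCN2C(=O)OC(C)(C)C)c2oc(-c3ccccc3)cc(=O)c12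
A2 | alternative 1 | tert-butyl (2R)-2-(2,6-dihydroxy-3-iodo-4-methoxyphenyl)piperidine-1-carboxylate | COc1cc(O)c([C@H]2CCCCN2C(=O)OC(C)(C)C)c(O)c1I
A3 | alternative 2 | (2R)-1-[(S)-tert-butylsulfinyl]-2-[4-methoxy-2,6-bis(methoxymethoxy)phenyl]piperidine | COCOc1cc(OC)cc(OCOC)c1[C@H]1CCCCN1[S@@](=O)C(C)(C)C
A4 | alternative 2 | (S)-N-[(E)-[4-methoxy-2,6-bis(methoxymethoxy)phenyl]methylidene]-2-methylpropane-2-sulfinamide | COCOc1cc(OC)cc(OCOC)c1/C=N/[S@@](=O)C(C)(C)C
A5 | alternative 2 | 4-chlorobutylmagnesium bromide | ClCCCC[Mg]Br
A6 | alternative 3 | tert-butyl (2R)-2-(2,6-dihydroxy-4-methoxyphenyl)piperidine-1-carboxylate | COc1cc(O)c([C@H]2CCCCN2C(=O)OC(C)(C)C)c(O)c1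
A7 | alternative 3 | tert-butyl N-[(E)-5-(2,6-dihydroxy-4-methoxyphenyl)pent-4-en-1-yl]carbamate | COc1cc(O)c(/C=C/CCCNC(=O)OC(C)(C)C)c(O)c1
A8 | alternative 3 | tert-butyl N-[5-(2-hydroxy-4-methoxy-6-oxocyclohexa-2,4-dien-1-ylidene)pentyl]carbamate | COC1=CC(=O)C(=CCCCCNC(=O)OC(C)(C)C)C(O)=C1
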